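The numbers in the tables are simulated on assumed constants.

The rate of making product at 10% conversion is the quantity at stake: I want its percent change in the flask for one percent more free catalyst charged.

| flask | starting material | reagent | free catalyst | impurity | remark |
|---|---|---|---|---|---|
| south | 1.8 M | 1.1 equiv | 0.069 mol% | 0.37 mM | run made earlier |
| north-west | 0.90 M | 0.80 equiv | 0.069 mol% | 0.37 mM | run made earlier |
| flask | 1.8 M | 0.800 equiv | 0.069 mol% | 0.37 mM |  |

| run | time / min | product / % | starting material / % |
|---|---|---|---|
| south | 1.50 | 2.6 | 97.8 |
| south | 5.00 | 7.9 | 92.2 |
| south | 10.0 | 14.4 | 84.6 |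
| south | 15.0 | 20.9 | 78.9 |
| south | 20.0 | 28.6 | 72.5 |
| south | 25.0 | 32.1 | 66.5 |
| south | 30.0 | 37.6 | 62.0 |
| north-west | 6.00 | 4.0 | 95.1 |
| north-west | 12.0 | 7.3 | 93.5 |
| north-west | 20.0 | 11.1 | 89.2 |
| north-west | 25.0 | 13.7 | 86.7 |
| north-west | 30.0 | 15.4 | 83.9 |

(scatter of a reading: 0.5 percentage points)

1. apparent order in free catalyst when 10% of the starting material are converted (percent change of the rate of making product for one percent more free catalyst charged)



My first way uses the charges. The flask holds 1.24 mM of catalyst and 0.37 mM of impurity. If each impurity takes one catalyst out early, as in a titration, 0.872 mM keeps working, and an added percent of charge lands wholly on that remainder. So I carry the poison multiplier, charged catalyst divided by charged catalyst minus impurity, which is 1.42 here and is my answer for the order. In the north-west run, 0.621 mM of catalyst meets the same impurity, leaving 0.251 mM, and the multiplier is 2.47.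

My second way uses the readings. Over the last reading of each run, first-order constants come to 0.0159 min⁻¹ for south and 0.00585 min⁻¹ for north-west, a read ratio of 2.72. Taken across the doubled catalyst charge, that is an order of 1.45. It looks like agreement, but it isn't one. Over the same doubling, the multiplier's rule predicts a ratio of 3.47, which is larger than the read 2.72, or an order of 1.80. The readings are the way that cheats here: the two runs also differ in starting material and reagent, so their ratio isn't the catalyst's own, and it spans a wide step, not the flask's one percent. I keep 1.42.

The forecast gives 1.3, with a range of 0.95 to 1.55, lower than mine, because it holds that the “data therefore suggest partial poisoning”.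

The flask gives 1.4, so at 10% conversion one percent more free catalyst charged buys about that percentage of extra rate of making product.

    reagent + free catalyst ⇌ catalyst intermediate A (K = 0.500 M⁻¹, k = 58.0 M⁻¹ min⁻¹)
    catalyst intermediate A ⇌ by-product + catalyst intermediate B (K = 2.20 M, k = 660 min⁻¹)
    catalyst intermediate B ⇌ catalyst intermediate C (K = 1.60, k = 79.0 min⁻¹)
    starting material + catalyst intermediate C ⇌ catalyst intermediate D (K = 8.90 M⁻¹, k = 2000 M⁻¹ min⁻¹)
    catalyst intermediate D → free catalyst + product (k = 180 min⁻¹)
    free catalyst + impurity → spent catalyst (k = 4700 M⁻¹ min⁻¹)

With impurity held as charged, free catalyst has a half-life of 0.399 min by the poisoning step alone, far shorter than the 7.47 min the flask takes to reach 10% conversion. The multiplier of 1.42 counts 29.8% of the charge as taken out, and at 4.00 min impurity is down to 0.0749% of its charge while spent catalyst stands at 29.8% of the catalyst charged.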